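The spiro-cyclohexene is opened retrosynthetically: its ring CH2 and spiro carbon lie opposite the C(Me)=CH double bond, so this ring is the [4+2] adduct of a 5-methylene tetronate and the (E,E)-2,4-dimethyl diene that ends the Z-butenyl chain. Because the tetronate is already joined through its acyl carbon to the quaternary decalin carbon, one thermal intramolecular Diels–Alder reaction forms the CH2–CH(Et) and spiro C–C(Me) bonds, closes the cyclohexene, creates the spiro centre and closes the 11-membered carbocycle. The precursor is a trans-decalin, made by an earlier intramolecular Diels–Alder reaction of an aldol-derived trienal, that carries a 3-acyl-4-methoxy-5-methylene tetronate and the dienyl side chain.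

Key step: step 24

Remark: the target is drawn as one enol tautomer of a 3-acyltetronic acid; the exocyclic enol geometry is taken as a tautomeric form and is not set separately.
Abbreviations: TBS = tert-butyldimethylsilyl, TBSO = tert-butyldimethylsilyloxy, BHT = 2,6-di-tert-butyl-4-methylphenol.

Step 1
Reactants: 1 (E)-2-methylpent-2-enal
Product: 2 ethyl (2E,4E)-2,4-dimethylhepta-2,4-dienoate
Conditions: Ph3P=C(Me)CO2Et (1.2 equiv), toluene, 90 °C
Reagents that add atoms: ethyl 2-(triphenylphosphoranylidene)propanoate, CCOC(=O)C(C)=P(c1ccccc1)(c1ccccc1)c1ccccc1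
Why: Wittig olefination with a stabilised α-methyl ylide should form the new trisubstituted alkene with E geometry and leave the existing E-alkene untouched.

Step 2
Reactants: 2 ethyl (2E,4E)-2,4-dimethylhepta-2,4-dienoate
Product: 3 (2E,4E)-2,4-dimethylhepta-2,4-dien-1-ol
Conditions: iBu2AlH (2.2 equiv), CH2Cl2, −78 to 0 °C
Reagents that add atoms: none
Why: Hydride reduction of the conjugated ester by iBu2AlH is a clean 1,2-process that should give the dienol without conjugate reduction or loss of alkene geometry.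

Step 3
Reactants: 3 (2E,4E)-2,4-dimethylhepta-2,4-dien-1-ol
Product: 4 (2E,4E)-1-bromo-2,4-dimethylhepta-2,4-diene
Conditions: CBr4, PPh3, CH2Cl2, 0 °C
Reagents that add atoms: tetrabromomethane, BrC(Br)(Br)Br
Why: The Appel reaction replaces the primary allylic hydroxyl by SN2 attack of bromide on the alkoxyphosphonium salt under neutral conditions, so the diene geometry should be kept and the labile bromide can be used crude.

Step 4
Reactants: 4 (2E,4E)-1-bromo-2,4-dimethylhepta-2,4-diene
Product: 5 [(3E,5E)-3,5-dimethylocta-3,5-dien-1-yl]triphenylphosphonium bromide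
Conditions: Ph3PCH3Br, n-BuLi, THF, 0 °C; then 4, −78 °C to rt
Reagents that add atoms: methyltriphenylphosphonium bromide, C[P+](c1ccccc1)(c1ccccc1)c1ccccc1.[Br-]
Why: C-Alkylation of the non-stabilised ylide Ph3P=CH2 by the primary allylic bromide (SN2) adds the P–CH2 carbon and gives the homoallylic phosphonium salt directly, a known one-carbon homologation of allylic halides.

Step 5
Reactants: 6 methyl 3,3-dimethoxypropanoate
Product: 7 3,3-dimethoxypropanal
Conditions: iBu2AlH (1.05 equiv), CH2Cl2, −78 °C
Reagents that add atoms: none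
Why: Partial ester reduction stops at the aluminium hemiacetal at −78 °C and releases the aldehyde only on work-up, and the sensitive β,β-dialkoxy aldehyde would be used at once as a cold solution.

Step 6
Reactants: 7 3,3-dimethoxypropanal
Product: 8 ethyl (2E,4E)-7,7-dimethoxyhepta-2,4-dienoate
Conditions: (EtO)2P(O)CH2CH=CHCO2Et, LiN(SiMe3)2, THF, −78 to 0 °C
Reagents that add atoms: triethyl 4-phosphonocrotonate, CCOC(=O)/C=C/CP(=O)(OCC)OCC
Why: The vinylogous Horner–Wadsworth–Emmons reaction of the preformed lithium phosphonate should give mainly the (2E,4E)-dienoate, and the cold amine-free conditions are chosen so that the aldehyde is olefinated before it can lose methanol by β-elimination.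

Step 7
Reactants: 8 ethyl (2E,4E)-7,7-dimethoxyhepta-2,4-dienoate
Product: 9 (2E,4E)-7,7-dimethoxyhepta-2,4-dien-1-ol
Conditions: iBu2AlH (2.2 equiv), CH2Cl2, −78 °C
Reagents that add atoms: none
Why: 1,2-Hydride reduction of the dienoate by iBu2AlH should give the dienol while the acetal is inert to the reagent at low temperature.

Step 8
Reactants: 9 (2E,4E)-7,7-dimethoxyhepta-2,4-dien-1-ol
Product: 10 (2E,4E)-7,7-dimethoxyhepta-2,4-dienal
Conditions: MnO2, CH2Cl2, rt
Reagents that add atoms: none
Why: MnO2 oxidises allylic alcohols selectively under neutral conditions, which should leave the acetal and the diene geometry intact.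

Step 9
Reactants: 10 (2E,4E)-7,7-dimethoxyhepta-2,4-dienal; 11 (S)-4-benzyl-3-propanoyloxazolidin-2-one
Product: 13 (S)-4-benzyl-3-[(2R,3R,4E,6E)-3-hydroxy-9,9-dimethoxy-2-methylnona-4,6-dienoyl]oxazolidin-2-one, via trimethylsilyl ether 12 (not isolated)
Conditions: MgCl2 (0.2 equiv), Et3N, TMSCl, EtOAc, rt; then MeOH, cat. CF3CO2H
Reagents that add atoms: none
Why: In this MgCl2-catalysed, silyl-trapped anti-aldol reaction the chelated magnesium (Z)-enolate of the (S)-benzyl imide should be attacked by the non-enolisable dienal on the face away from the benzyl group through a boat-like transition state, which sets C2 (R) and C3 (R) anti, and acidic methanol then removes the silyl group while acetal exchange is degenerate.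

Step 10
Reactants: 13 (S)-4-benzyl-3-[(2R,3R,4E,6E)-3-hydroxy-9,9-dimethoxy-2-methylnona-4,6-dienoyl]oxazolidin-2-one
Product: 14 (2R,3R,4E,6E)-3-hydroxy-N,9,9-trimethoxy-N,2-dimethylnona-4,6-dienamide
Conditions: MeNH(OMe)·HCl, AlMe3, CH2Cl2/THF, −20 to 0 °C
Reagents that add atoms: N,O-dimethylhydroxylamine hydrochloride, CNOC.Cl
Why: Aluminium-amide transamidation (Weinreb amide formation) attacks the exocyclic imide carbonyl with help from the neighbouring aluminium alkoxide and should release the auxiliary without epimerisation or retro-aldol cleavage.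

Step 11
Reactants: 14 (2R,3R,4E,6E)-3-hydroxy-N,9,9-trimethoxy-N,2-dimethylnona-4,6-dienamide
Product: 15 tert-butyl (4R,5R,6E,8E)-5-hydroxy-11,11-dimethoxy-4-methyl-3-oxoundeca-6,8-dienoate
Conditions: t-BuOAc, LiN(iPr)2 (5 equiv each), THF, −78 to −30 °C
Reagents that add atoms: tert-butyl acetate, CC(=O)OC(C)(C)C
Why: In this crossed Claisen-type acylation the excess lithium enolate adds to the Weinreb amide to give a chelated tetrahedral intermediate that collapses to the β-keto ester only on work-up, so neither over-addition nor epimerisation of the methyl-bearing centre is expected.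

Step 12
Reactants: 15 tert-butyl (4R,5R,6E,8E)-5-hydroxy-11,11-dimethoxy-4-methyl-3-oxoundeca-6,8-dienoate
Product: 16 tert-butyl (3S,4S,5R,6E,8E)-3,5-dihydroxy-11,11-dimethoxy-4-methylundeca-6,8-dienoate
Conditions: Et2BOMe, THF/MeOH (4:1), −78 °C; NaBH4; then MeOH co-evaporation
Reagents that add atoms: none
Why: In the Narasaka–Prasad reduction the boron-chelated β-hydroxy ketone, with its dienyl and methyl groups equatorial, takes external hydride axially, which should set C3 (S) 1,3-syn to the existing carbinol and complete the anti,anti stereotriad.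

Step 13
Reactants: 16 tert-butyl (3S,4S,5R,6E,8E)-3,5-dihydroxy-11,11-dimethoxy-4-methylundeca-6,8-dienoate
Product: 17 tert-butyl (3S,4S,5R,6E,8E)-3,5-bis(TBSO)-11,11-dimethoxy-4-methylundeca-6,8-dienoate
Conditions: TBSOTf (3 equiv), 2,6-lutidine, CH2Cl2, −78 to −40 °C
Reagents that add atoms: tert-butyldimethylsilyl trifluoromethanesulfonate, CC(C)(C)[Si](C)(C)OS(=O)(=O)C(F)(F)F
Why: Silylation with the silyl triflate and a hindered base caps both secondary hydroxyls as separate ethers, and the low temperature and excess lutidine should spare the dimethyl acetal and the tert-butyl ester.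

Step 14
Reactants: 17 tert-butyl (3S,4S,5R,6E,8E)-3,5-bis(TBSO)-11,11-dimethoxy-4-methylundeca-6,8-dienoate
Product: 18 (3S,4S,5R,6E,8E)-3,5-bis(TBSO)-11,11-dimethoxy-4-methylundeca-6,8-dien-1-ol
Conditions: iBu2AlH (3 equiv), CH2Cl2, −78 to −20 °C
Reagents that add atoms: none
Why: Full hydride reduction of the hindered tert-butyl ester to the primary alcohol is more dependable than stopping at the aldehyde, and neither the silyl ethers nor the acetal react with iBu2AlH at this temperature.

Step 15
Reactants: 18 (3S,4S,5R,6E,8E)-3,5-bis(TBSO)-11,11-dimethoxy-4-methylundeca-6,8-dien-1-ol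
Product: 19 (3S,4S,5R,6E,8E)-3,5-bis(TBSO)-11,11-dimethoxy-4-methylundeca-6,8-dienal
Conditions: Dess–Martin periodinane, pyridine, CH2Cl2, 0 °C to rt
Reagents that add atoms: none
Why: Dess–Martin oxidation under buffered, non-basic conditions should give the β-silyloxy aldehyde without β-elimination or acetal cleavage.

Step 16
Reactants: 19 (3S,4S,5R,6E,8E)-3,5-bis(TBSO)-11,11-dimethoxy-4-methylundeca-6,8-dienal
Product: 20 (2E,5S,6S,7R,8E,10E)-5,7-bis(TBSO)-13,13-dimethoxy-2,6-dimethyltrideca-2,8,10-trienal
Conditions: Ph3P=C(Me)CHO (2 equiv), toluene, 70 °C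
Reagents that add atoms: 2-(triphenylphosphoranylidene)propanal, CC(C=O)=P(c1ccccc1)(c1ccccc1)c1ccccc1
Why: Wittig olefination with the formyl-stabilised ylide gives the (E)-2-methyl enal in one step and stops there because the product enal is far less electrophilic than the saturated aldehyde, the temperature being held below that at which the triene cyclises.

Step 17
Reactants: 20 (2E,5S,6S,7R,8E,10E)-5,7-bis(TBSO)-13,13-dimethoxy-2,6-dimethyltrideca-2,8,10-trienal
Product: 21 (1R,2R,4aS,5R,6S,7S,8aR)-5,7-bis(TBSO)-2-(2,2-dimethoxyethyl)-1,6-dimethyl-1,2,4a,5,6,7,8,8a-octahydronaphthalene-1-carbaldehyde (trans-fused decalin)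
Conditions: toluene (0.01 M), BHT, 110 °C
Reagents that add atoms: none
Why: This intramolecular Diels–Alder reaction of the (E)-2-methyl enal with the (E,E)-diene should pass through a chair-like four-carbon tether with both silyloxy groups equatorial, the methyl axial and the formyl group endo, which gives the trans-fused decalin and sets quaternary C1, C2 and both ring-fusion centres relative to the stereotriad, thermal activation being chosen because the acetal would not tolerate a strong Lewis acid.

Step 18
Reactants: 21 (1R,2R,4aS,5R,6S,7S,8aR)-5,7-bis(TBSO)-2-(2,2-dimethoxyethyl)-1,6-dimethyl-1,2,4a,5,6,7,8,8a-octahydronaphthalene-1-carbaldehyde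
Product: 22 (1R,2R,4aS,5R,6S,7S,8aR)-5,7-bis(TBSO)-1,6-dimethyl-2-(2-oxoethyl)-1,2,4a,5,6,7,8,8a-octahydronaphthalene-1-carbaldehyde
Conditions: SiO2, 10% aq. (CO2H)2, CH2Cl2, rt; azeotropic drying (toluene)
Reagents that add atoms: water, O
Why: Mild acid-catalysed acetal hydrolysis on wet silica frees the CH2CHO arm while the hindered secondary silyl ethers and the non-enolisable quaternary aldehyde are unaffected.

Step 19
Reactants: 22 (1R,2R,4aS,5R,6S,7S,8aR)-5,7-bis(TBSO)-1,6-dimethyl-2-(2-oxoethyl)-1,2,4a,5,6,7,8,8a-octahydronaphthalene-1-carbaldehyde; 5 [(3E,5E)-3,5-dimethylocta-3,5-dien-1-yl]triphenylphosphonium bromide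
Product: 24 (1R,2R,4aS,5R,6S,7S,8aR)-5,7-bis(TBSO)-2-[(2Z,5E,7E)-5,7-dimethyldeca-2,5,7-trien-1-yl]-1,6-dimethyl-1,2,4a,5,6,7,8,8a-octahydronaphthalene-1-carbaldehyde, via phosphorus ylide 23 (not isolated)
Conditions: 5, NaN(SiMe3)2 (1.0 equiv), THF, −78 to 0 °C; then 22, −78 to −20 °C
Reagents that add atoms: none
Why: The Wittig reaction of the non-stabilised, lithium-free ylide proceeds through the kinetically favoured cis-oxaphosphetane to the Z-alkene, and one equivalent at −78 °C should take only the unhindered CH2CHO because the other aldehyde sits on a quaternary ring carbon.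

Step 20
Reactants: 25 4-methoxyfuran-2(5H)-one
Product: 27 5-(hydroxymethyl)-4-methoxyfuran-2(5H)-one (racemic), via 5-lithio tetronate 26 (not isolated)
Conditions: LiN(iPr)2, THF, −78 °C; then CH2O (gas, from cracked paraformaldehyde)
Reagents that add atoms: formaldehyde, C=O
Why: Deprotonation of methyl tetronate occurs at C5 to give the 2-oxidofuran dienolate, which undergoes aldol addition to formaldehyde at C5, and the racemic centre so formed is destroyed in the next step.

Step 21
Reactants: 27 5-(hydroxymethyl)-4-methoxyfuran-2(5H)-one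
Product: 29 4-methoxy-5-methylenefuran-2(5H)-one, via mesylate 28 (not isolated)
Conditions: MsCl, Et3N (3 equiv), CH2Cl2, 0 °C to rt
Reagents that add atoms: none
Why: Mesylation followed by E1cB elimination through the acidic C5–H installs the exocyclic alkene, and the polymerisation-prone product would be kept as a cold BHT-stabilised solution and used the same day.

Step 22
Reactants: 29 4-methoxy-5-methylenefuran-2(5H)-one; 24 (1R,2R,4aS,5R,6S,7S,8aR)-5,7-bis(TBSO)-2-[(2Z,5E,7E)-5,7-dimethyldeca-2,5,7-trien-1-yl]-1,6-dimethyl-1,2,4a,5,6,7,8,8a-octahydronaphthalene-1-carbaldehyde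
Product: 31 3-[hydroxy(decalin-1-yl)methyl]-4-methoxy-5-methylenefuran-2(5H)-one in which the decalin-1-yl group is that of 24 (both carbinol epimers), via 3-lithio methylene tetronate 30 (not isolated)
Conditions: 29 (2 equiv), LiN(iPr)2, THF, −95 °C, 10 min; then 24, −78 to −40 °C
Reagents that add atoms: none
Why: With no C5–H left, the amide base should remove the only acidic proton, the vinylic C3–H next to the lactone carbonyl, and the resulting vinyllithium adds 1,2 to the non-enolisable neopentyl aldehyde (vinylic lithiation and carbonyl addition, as used to join tetronates to hindered decalin aldehydes), the new carbinol centre being irrelevant because it is oxidised next.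

Step 23
Reactants: 31 3-[hydroxy(decalin-1-yl)methyl]-4-methoxy-5-methylenefuran-2(5H)-one (both epimers)
Product: 32 3-(decalin-1-ylcarbonyl)-4-methoxy-5-methylenefuran-2(5H)-one in which the acyl group is the (1R,2R,4aS,5R,6S,7S,8aR)-5,7-bis(TBSO)-2-[(2Z,5E,7E)-5,7-dimethyldeca-2,5,7-trien-1-yl]-1,6-dimethyl-octahydronaphthalene-1-carbonyl group
Conditions: Dess–Martin periodinane, pyridine, CH2Cl2, 0 °C
Reagents that add atoms: none
Why: Dess–Martin oxidation converts both carbinol epimers into the single ketone under neutral conditions that the methylene tetronate, the diene and the silyl ethers should tolerate, and the product would be taken on without storage.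

Step 24
Reactants: 32 3-(decalin-1-ylcarbonyl)-4-methoxy-5-methylenefuran-2(5H)-one carrying the dienyl chain
Product: 33 O-methyl bis-TBS spirotetronate macrocycle (target skeleton with the tetronate as its 4-methyl ether and both hydroxyls as TBS ethers; on the new cyclohexene the ethyl group, the chain CH2 and the lactone oxygen lie on one face, the C-methyl and tetronate C4 on the other)
Conditions: toluene (0.002 M, degassed), BHT, 100 °C
Reagents that add atoms: none
Why: The electron-rich (E,E)-2,4-dimethyl diene at the chain end and the exocyclic C5=CH2 of the tetronate, whose LUMO is lowered by conjugation through C4=C3 to the lactone and 3-acyl carbonyls, should undergo a concerted, asynchronous, thermally allowed intramolecular Diels–Alder reaction in which the CH2–CH(Et) bond runs ahead of the spiro C–C(Me) bond. The closest known reaction type is the thermal intramolecular [4+2] addition of a chain-terminal diene to a 3-acyl-4-methoxy-5-methylene tetronate that closes an 11-membered spirotetronate carbocycle. The cyclohexene closes as the six-membered cycloadduct, and the 11-membered ring closes in the same event through the bond from tetronate C5 to the C(Me) terminus, because the tether runs from that terminus through the Z-butenyl chain, decalin C2 and C1 and the acyl carbon to tetronate C3, whereas the reversed regiochemistry would need a 12-membered ring and electronically mismatched termini. The CH(Et) and quaternary C(Me) centres follow from suprafacial addition to the (E,E)-diene (ethyl and chain CH2 cis), and the spiro centre from the orientation with the lactone oxygen under the diene and the C4(OMe) carbon outside, the only one that the short tether and the planar acyl tetronate should allow. The step needs a single diene face, which the adjacent decalin centres C1 and C2 acting through the Z-alkene are expected to select, and it needs cyclisation to outrun oligomerisation, for which high dilution, BHT and the allylic strain between the two diene methyls (disfavouring s-trans) are relied on. The tetronate is kept as its neutral methyl ether so that the dienophile stays conjugated and is not deactivated as an anion.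

Step 25
Reactants: 33 O-methyl bis-TBS spirotetronate macrocycle
Product: 34 bis-TBS ether of the target (free 3-acyltetronic acid)
Conditions: LiCl, DMSO, 50 °C; then dilute aq. HCl
Reagents that add atoms: none
Why: Chloride demethylates the vinylogous methyl ester by SN2 attack at the methyl group with the stabilised 3-acyltetronate as leaving group, which frees the tetronic acid without touching silyl ethers or alkenes.

Step 26
Reactants: 34 bis-TBS ether of the target
Product: 35 CNP0259772.1
Conditions: HF (48% aq.), MeCN, 0 °C to rt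
Reagents that add atoms: none
Why: Fluoride-assisted acidic desilylation should cleave both secondary TBS ethers and leave the acyltetronic acid, the alkenes and all stereocentres untouched, giving the target.

Compound list
1 | (E)-2-methylpent-2-enal | CC/C=C(\C)C=O | starting material
2 | ethyl (2E,4E)-2,4-dimethylhepta-2,4-dienoate | CC/C=C(\C)/C=C(\C)C(=O)OCC | intermediate
3 | (2E,4E)-2,4-dimethylhepta-2,4-dien-1-ol | CC/C=C(\C)/C=C(\C)CO | intermediate
4 | (2E,4E)-1-bromo-2,4-dimethylhepta-2,4-diene | CC/C=C(\C)/C=C(\C)CBr | intermediate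
5 | [(3E,5E)-3,5-dimethylocta-3,5-dien-1-yl]triphenylphosphonium bromide | CC/C=C(\C)/C=C(\C)CC[P+](c1ccccc1)(c1ccccc1)c1ccccc1.[Br-] | intermediate
6 | methyl 3,3-dimethoxypropanoate | COC(OC)CC(=O)OC | starting material
7 | 3,3-dimethoxypropanal | COC(OC)CC=O | intermediate
8 | ethyl (2E,4E)-7,7-dimethoxyhepta-2,4-dienoate | COC(OC)C/C=C/C=C/C(=O)OCC | intermediate
9 | (2E,4E)-7,7-dimethoxyhepta-2,4-dien-1-ol | COC(OC)C/C=C/C=C/CO | intermediate
10 | (2E,4E)-7,7-dimethoxyhepta-2,4-dienal | COC(OC)C/C=C/C=C/C=O | intermediate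
11 | (S)-4-benzyl-3-propanoyloxazolidin-2-one | CCC(=O)N1C(=O)OC[C@@H]1Cc1ccccc1 | starting material
12 | (S)-4-benzyl-3-[(2R,3R,4E,6E)-9,9-dimethoxy-2-methyl-3-(trimethylsilyloxy)nona-4,6-dienoyl]oxazolidin-2-one | COC(OC)C/C=C/C=C/[C@@H](O[Si](C)(C)C)[C@@H](C)C(=O)N1C(=O)OC[C@@H]1Cc1ccccc1 | intermediate
13 | (S)-4-benzyl-3-[(2R,3R,4E,6E)-3-hydroxy-9,9-dimethoxy-2-methylnona-4,6-dienoyl]oxazolidin-2-one | COC(OC)C/C=C/C=C/[C@@H](O)[C@@H](C)C(=O)N1C(=O)OC[C@@H]1Cc1ccccc1 | intermediate
14 | (2R,3R,4E,6E)-3-hydroxy-N,9,9-trimethoxy-N,2-dimethylnona-4,6-dienamide | COC(OC)C/C=C/C=C/[C@@H](O)[C@@H](C)C(=O)N(C)OC | intermediate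
15 | tert-butyl (4R,5R,6E,8E)-5-hydroxy-11,11-dimethoxy-4-methyl-3-oxoundeca-6,8-dienoate | COC(OC)C/C=C/C=C/[C@@H](O)[C@@H](C)C(=O)CC(=O)OC(C)(C)C | intermediate
16 | tert-butyl (3S,4S,5R,6E,8E)-3,5-dihydroxy-11,11-dimethoxy-4-methylundeca-6,8-dienoate | COC(OC)C/C=C/C=C/[C@@H](O)[C@@H](C)[C@@H](O)CC(=O)OC(C)(C)C | intermediate
17 | tert-butyl (3S,4S,5R,6E,8E)-3,5-bis(tert-butyldimethylsilyloxy)-11,11-dimethoxy-4-methylundeca-6,8-dienoate | COC(OC)C/C=C/C=C/[C@@H](O[Si](C)(C)C(C)(C)C)[C@@H](C)[C@@H](O[Si](C)(C)C(C)(C)C)CC(=O)OC(C)(C)C | intermediate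
18 | (3S,4S,5R,6E,8E)-3,5-bis(tert-butyldimethylsilyloxy)-11,11-dimethoxy-4-methylundeca-6,8-dien-1-ol | COC(OC)C/C=C/C=C/[C@@H](O[Si](C)(C)C(C)(C)C)[C@@H](C)[C@@H](O[Si](C)(C)C(C)(C)C)CCO | intermediate
19 | (3S,4S,5R,6E,8E)-3,5-bis(tert-butyldimethylsilyloxy)-11,11-dimethoxy-4-methylundeca-6,8-dienal | COC(OC)C/C=C/C=C/[C@@H](O[Si](C)(C)C(C)(C)C)[C@@H](C)[C@@H](O[Si](C)(C)C(C)(C)C)CC=O | intermediate
20 | (2E,5S,6S,7R,8E,10E)-5,7-bis(tert-butyldimethylsilyloxy)-13,13-dimethoxy-2,6-dimethyltrideca-2,8,10-trienal | COC(OC)C/C=C/C=C/[C@@H](O[Si](C)(C)C(C)(C)C)[C@@H](C)[C@@H](O[Si](C)(C)C(C)(C)C)C/C=C(\C)C=O | intermediate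
21 | (1R,2R,4aS,5R,6S,7S,8aR)-5,7-bis(tert-butyldimethylsilyloxy)-2-(2,2-dimethoxyethyl)-1,6-dimethyl-1,2,4a,5,6,7,8,8a-octahydronaphthalene-1-carbaldehyde | COC(OC)C[C@@H]1C=C[C@@H]2[C@@H](O[Si](C)(C)C(C)(C)C)[C@@H](C)[C@@H](O[Si](C)(C)C(C)(C)C)C[C@H]2[C@]1(C)C=O | intermediate
22 | (1R,2R,4aS,5R,6S,7S,8aR)-5,7-bis(tert-butyldimethylsilyloxy)-1,6-dimethyl-2-(2-oxoethyl)-1,2,4a,5,6,7,8,8a-octahydronaphthalene-1-carbaldehyde | O=CC[C@@H]1C=C[C@@H]2[C@@H](O[Si](C)(C)C(C)(C)C)[C@@H](C)[C@@H](O[Si](C)(C)C(C)(C)C)C[C@H]2[C@]1(C)C=O | intermediate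
23 | [(3E,5E)-3,5-dimethylocta-3,5-dien-1-ylidene]triphenylphosphorane | CC/C=C(\C)/C=C(\C)CC=P(c1ccccc1)(c1ccccc1)c1ccccc1 | intermediate
24 | (1R,2R,4aS,5R,6S,7S,8aR)-5,7-bis(tert-butyldimethylsilyloxy)-2-[(2Z,5E,7E)-5,7-dimethyldeca-2,5,7-trien-1-yl]-1,6-dimethyl-1,2,4a,5,6,7,8,8a-octahydronaphthalene-1-carbaldehyde | CC/C=C(\C)/C=C(\C)C/C=C\C[C@@H]1C=C[C@@H]2[C@@H](O[Si](C)(C)C(C)(C)C)[C@@H](C)[C@@H](O[Si](C)(C)C(C)(C)C)C[C@H]2[C@]1(C)C=O | intermediate
25 | 4-methoxyfuran-2(5H)-one (methyl tetronate) | COC1=CC(=O)OC1 | starting material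
26 | 5-lithio-4-methoxyfuran-2(5H)-one | COC1=CC(=O)OC1[Li] | intermediate
27 | 5-(hydroxymethyl)-4-methoxyfuran-2(5H)-one (racemic) | COC1=CC(=O)OC1CO | intermediate
28 | (3-methoxy-5-oxo-2,5-dihydrofuran-2-yl)methyl methanesulfonate (racemic) | COC1=CC(=O)OC1COS(C)(=O)=O | intermediate
29 | 4-methoxy-5-methylenefuran-2(5H)-one | COC1=CC(=O)OC1=C | intermediate
30 | 3-lithio-4-methoxy-5-methylenefuran-2(5H)-one | COC1=C([Li])C(=O)OC1=C | intermediate
31 | 3-{hydroxy[(1R,2R,4aS,5R,6S,7S,8aR)-5,7-bis(tert-butyldimethylsilyloxy)-2-[(2Z,5E,7E)-5,7-dimethyldeca-2,5,7-trien-1-yl]-1,6-dimethyl-1,2,4a,5,6,7,8,8a-octahydronaphthalen-1-yl]methyl}-4-methoxy-5-methylenefuran-2(5H)-one (both carbinol epimers) | CC/C=C(\C)/C=C(\C)C/C=C\C[C@@H]1C=C[C@@H]2[C@@H](O[Si](C)(C)C(C)(C)C)[C@@H](C)[C@@H](O[Si](C)(C)C(C)(C)C)C[C@H]2[C@]1(C)C(O)C1=C(OC)C(=C)OC1=O | intermediate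
32 | 3-{[(1R,2R,4aS,5R,6S,7S,8aR)-5,7-bis(tert-butyldimethylsilyloxy)-2-[(2Z,5E,7E)-5,7-dimethyldeca-2,5,7-trien-1-yl]-1,6-dimethyl-1,2,4a,5,6,7,8,8a-octahydronaphthalen-1-yl]carbonyl}-4-methoxy-5-methylenefuran-2(5H)-one | CC/C=C(\C)/C=C(\C)C/C=C\C[C@@H]1C=C[C@@H]2[C@@H](O[Si](C)(C)C(C)(C)C)[C@@H](C)[C@@H](O[Si](C)(C)C(C)(C)C)C[C@H]2[C@]1(C)C(=O)C1=C(OC)C(=C)OC1=O | intermediate
33 | O-methyl bis-TBS spirotetronate macrocycle: 4-methoxy tetronate spiro-fused at C5 to the ethyl-dimethyl-cyclohexene, acylated at C3 by decalin C1, 11-membered carbocycle closed through the (Z)-butenyl chain, both decalin hydroxyls as TBS ethers | CC[C@@H]1C[C@]23OC(=O)C(C(=O)[C@@]4(C)[C@@H]5C[C@H](O[Si](C)(C)C(C)(C)C)[C@H](C)[C@H](O[Si](C)(C)C(C)(C)C)[C@H]5C=C[C@H]4C/C=C\C[C@]2(C)C=C1C)=C3OC | intermediate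
34 | bis-TBS ether of the target (free 3-acyltetronic acid, drawn as the enol tautomer of the target) | CC[C@@H]1C[C@]23OC(=O)/C(=C(\O)[C@@]4(C)[C@@H]5C[C@H](O[Si](C)(C)C(C)(C)C)[C@H](C)[C@H](O[Si](C)(C)C(C)(C)C)[C@H]5C=C[C@H]4C/C=C\C[C@]2(C)C=C1C)C3=O | intermediate
35 | CNP0259772.1: 11-membered carbocyclic spirotetronate with trans-decalin diol, (Z)-butenyl bridge and ethyl-dimethyl-spirocyclohexene | CC[C@@H]1C[C@]23OC(=O)/C(=C(\O)[C@@]4(C)[C@@H]5C[C@H](O)[C@H](C)[C@H](O)[C@H]5C=C[C@H]4C/C=C\C[C@]2(C)C=C1C)C3=O | target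

Total step count: 26. Longest linear sequence: 20 steps (from 6 to 35 through steps 5–19 and 22–26).

Steps most likely to fail

Step 24 (key cycloaddition). The cycloaddition may take the wrong diene face or the wrong endo/exo orientation, or the methylene tetronate may oligomerise faster than the hindered, 1,1-disubstituted diene terminus reacts. The fallback forms the spiro ring first and closes the macrocycle at the acyl–tetronate bond. It sets out from aldehyde 24 and methylene tetronate 29 (in excess), which are heated in toluene with BHT at 120–140 °C in a sealed tube, so that the chain-end diene adds intermolecularly. The electronic bias (largest diene coefficient at CH(Et), largest dienophile coefficient at the exocyclic CH2) should give the same regiochemistry. The product is the spirotetronate aldehyde F1, formed without facial control from the remote decalin, so its diastereomers would be separated by chromatography. The correct isomer is deprotonated at tetronate C3 with lithium 2,2,6,6-tetramethylpiperidide in dilute THF at −78 °C, and the vinyllithium adds to the non-enolisable neopentyl aldehyde to close the 11-membered ring as the macrocyclic carbinol F2. Dess–Martin oxidation of F2 returns to 33.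

Step 22 (tetronate lithiation and addition). Anionic oligomerisation or conjugate addition at the exocyclic methylene during lithiation, or slow addition to the neopentyl aldehyde, may consume 29. The fallback carries the methylene in latent form and sets out from methyl tetronate 25. C5 methylation (LiN(iPr)2, MeI, THF, −78 °C) gives 4-methoxy-5-methylfuran-2(5H)-one F3. A second C5 deprotonation and selenenylation (LiN(iPr)2, PhSeBr) gives 4-methoxy-5-methyl-5-(phenylselanyl)furan-2(5H)-one F4, which has neither a C5–H nor an acceptor alkene. C3 lithiation of F4 (LiN(iPr)2, THF, −78 °C) and addition to 24 give the selenide carbinol F5. H2O2 and pyridine in CH2Cl2 at 0 °C to rt oxidise selenium to the selenoxide F6, whose syn-elimination can only take a methyl hydrogen and unveils the exocyclic methylene, returning to carbinol 31.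

Step 19 (mono-olefination of the dialdehyde). The ylide may not discriminate completely between the two aldehydes, or the cis-disposed dialdehyde may be held as a cyclic hydrate and react sluggishly. The fallback removes the competing aldehyde temporarily and sets out from 21. NaBH4 in MeOH at 0 °C reduces the neopentyl aldehyde to the primary alcohol F7 with the acetal intact. Acetal hydrolysis (aqueous oxalic acid on SiO2) gives the six-membered lactol F8. Excess ylide 23 (2.5 equiv, THF, −78 °C to rt) olefinates the ring-opened hydroxy aldehyde Z-selectively to the hydroxy triene F9. Dess–Martin oxidation of the neopentyl alcohol returns to 24.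

Further compounds
F1 | step 24 | spirotetronate aldehyde from the intermolecular cycloaddition (4-methoxy tetronate with free C3–H spiro-fused to the cyclohexene, decalin-1-carbaldehyde intact; desired diastereomer shown) | CC[C@@H]1C[C@]2(OC(=O)C=C2OC)[C@](C)(C/C=C\C[C@@H]3C=C[C@@H]4[C@@H](O[Si](C)(C)C(C)(C)C)[C@@H](C)[C@@H](O[Si](C)(C)C(C)(C)C)C[C@H]4[C@]3(C)C=O)C=C1C
F2 | step 24 | macrocyclic carbinol (33 with the decalin ketone as CH(OH), both epimers) | CC[C@@H]1C[C@]23OC(=O)C(C(O)[C@@]4(C)[C@@H]5C[C@H](O[Si](C)(C)C(C)(C)C)[C@H](C)[C@H](O[Si](C)(C)C(C)(C)C)[C@H]5C=C[C@H]4C/C=C\C[C@]2(C)C=C1C)=C3OC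
F3 | step 22 | 4-methoxy-5-methylfuran-2(5H)-one (racemic) | COC1=CC(=O)OC1C
F4 | step 22 | 4-methoxy-5-methyl-5-(phenylselanyl)furan-2(5H)-one (racemic) | COC1=CC(=O)OC1(C)[Se]c1ccccc1
F5 | step 22 | selenide carbinol (31 with C5 of the tetronate bearing methyl and phenylselanyl in place of the methylene; mixture of epimers) | CC/C=C(\C)/C=C(\C)C/C=C\C[C@@H]1C=C[C@@H]2[C@@H](O[Si](C)(C)C(C)(C)C)[C@@H](C)[C@@H](O[Si](C)(C)C(C)(C)C)C[C@H]2[C@]1(C)C(O)C1=C(OC)C(C)([Se]c2ccccc2)OC1=O
F6 | step 22 | selenoxide of F5 | CC/C=C(\C)/C=C(\C)C/C=C\C[C@@H]1C=C[C@@H]2[C@@H](O[Si](C)(C)C(C)(C)C)[C@@H](C)[C@@H](O[Si](C)(C)C(C)(C)C)C[C@H]2[C@]1(C)C(O)C1=C(OC)C(C)([Se](=O)c2ccccc2)OC1=O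
F7 | step 19 | [(1R,2R,4aS,5R,6S,7S,8aR)-5,7-bis(tert-butyldimethylsilyloxy)-2-(2,2-dimethoxyethyl)-1,6-dimethyl-1,2,4a,5,6,7,8,8a-octahydronaphthalen-1-yl]methanol | COC(OC)C[C@@H]1C=C[C@@H]2[C@@H](O[Si](C)(C)C(C)(C)C)[C@@H](C)[C@@H](O[Si](C)(C)C(C)(C)C)C[C@H]2[C@]1(C)CO
F8 | step 19 | six-membered lactol fused across decalin C1–C2 (both anomers) | OC1C[C@@H]2C=C[C@@H]3[C@@H](O[Si](C)(C)C(C)(C)C)[C@@H](C)[C@@H](O[Si](C)(C)C(C)(C)C)C[C@H]3[C@]2(C)CO1
F9 | step 19 | [(1R,2R,4aS,5R,6S,7S,8aR)-5,7-bis(tert-butyldimethylsilyloxy)-2-[(2Z,5E,7E)-5,7-dimethyldeca-2,5,7-trien-1-yl]-1,6-dimethyl-1,2,4a,5,6,7,8,8a-octahydronaphthalen-1-yl]methanol | CC/C=C(\C)/C=C(\C)C/C=C\C[C@@H]1C=C[C@@H]2[C@@H](O[Si](C)(C)C(C)(C)C)[C@@H](C)[C@@H](O[Si](C)(C)C(C)(C)C)C[C@H]2[C@]1(C)CO
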